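**Plan** (target numbering: dihydronaphthalene C1–C4, C4a–C8a; pyrone = ring A, carbocycle = ring B)
1. Retrosynthetic cuts, in order: the two O-benzyl groups; the aryl–vinyl bond C4–C4a of ring B, together with a temporary γ-lactone (C2–CO–O–C4) and the tert-butyl ester; the C2–C3 bond; the C1–aryl bond; the enal C=C; the pyrone ring.
2. Forward: ring A is built first (ethyl 3-methylbut-2-enoate + diethyl oxalate), its 4-methyl group becomes an (E)-enal, the aryl group is added at C1, methyl 3-nitroacrylate supplies C3/C4 at C2, and ring B closes last.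
3. Enabling feature: the C2 carboxyl and C4 are 1,4-related, so the C4 aldehyde is stored as a five-membered pseudo-acid lactone that is not in the target; C4a is para to the C7 oxygen; C3–H, next to the methyl ester, is the only hydrogen β to C4.
4. Key event: acid ionises the lactol to an acyloxycarbenium ion, C4a closes ring B onto C4, and the bridged lactone opens by loss of H-3. This places the C3=C4 double bond, frees the C2 acid beside the intact C3 methyl ester and leaves C1/C2 untouched.
5. Stereochemistry: C1 from ligand-controlled rhodium-catalysed 1,4-arylation; C2 from catalyst-controlled enamine Michael addition; the centres at C3 and C4 of the intermediates are erased.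

Key step: step 11

Remarks: the aldehyde set free in step 10 is assumed to rest as the cyclic pseudo-acid 21 (ring–chain tautomer of 20); both tautomers give the same cation in step 11. The facial sense in step 5 is assigned from the accepted model for this ligand class; should it prove opposite, the (1S,4S) ligand is used. The descriptor of the diaryl methine changes from S (11–21) to R (22–25) with no change in space, because ring closure raises the CIP rank of the aryl group above the pyrone.

**Step 1**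
Reactants: 1 ethyl 3-methylbut-2-enoate; 2 diethyl oxalate
Product: 5 4-methyl-2-oxo-2H-pyran-6-carboxylic acid, via potassium dienolate 3 (not isolated), via ethyl pyronecarboxylate 4 (not isolated)
Conditions: KOEt, EtOH/Et2O, 0 °C to rt; then conc. aq. HCl, 100 °C
Reagents that add atoms: water, O
Why: Vinylogous Claisen condensation at the γ-methyl group, then acid-mediated lactonisation of the 2-hydroxymuconate and ester hydrolysis, is the classical entry to 4-substituted 2-pyrone-6-carboxylic acids and creates no stereocenter.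

**Step 2**
Reactants: 5 4-methyl-2-oxo-2H-pyran-6-carboxylic acid
Product: 6 tert-butyl 4-methyl-2-oxo-2H-pyran-6-carboxylate
Conditions: tert-butyl 2,2,2-trichloroacetimidate, BF3·OEt2 (cat.), CH2Cl2/cyclohexane, rt
Reagents that add atoms: tert-butyl 2,2,2-trichloroacetimidate, CC(C)(C)OC(=N)C(Cl)(Cl)Cl
Why: Acid-catalysed O-tert-butylation by the imidate (tert-butyl cation transfer) esterifies the acid without the nucleophilic bases that open 2-pyrones, and the ester is later cleaved by the acid of step 11.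

**Step 3**
Reactants: 6 tert-butyl 4-methyl-2-oxo-2H-pyran-6-carboxylate
Product: 7 tert-butyl 4-formyl-2-oxo-2H-pyran-6-carboxylate
Conditions: SeO2 (1.5 equiv), 1,4-dioxane (trace H2O), 100 °C
Reagents that add atoms: selenium dioxide, O=[Se]=O
Why: Riley oxidation of the vinylogously activated 4-methyl group (ene reaction then [2,3]-shift), as known for 4-methylcoumarins and methyl-2-pyrones, should stop at the aldehyde.

**Step 4**
Reactants: 7 tert-butyl 4-formyl-2-oxo-2H-pyran-6-carboxylate; 8 2-(triphenylphosphoranylidene)acetaldehyde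
Product: 9 tert-butyl 2-oxo-4-[(1E)-3-oxoprop-1-en-1-yl]-2H-pyran-6-carboxylate
Conditions: toluene, 50 °C
Reagents that add atoms: none
Why: Wittig olefination with the stabilised formylmethylene ylide should give the (E)-enal, and the electron-poor aldehyde 7 reacts faster than the product enal, which limits double homologation.

**Step 5**
Reactants: 9 tert-butyl 2-oxo-4-[(1E)-3-oxoprop-1-en-1-yl]-2H-pyran-6-carboxylate; 10 [3,4-bis(benzyloxy)phenyl]boronic acid
Product: 11 tert-butyl 4-[(1S)-1-[3,4-bis(benzyloxy)phenyl]-3-oxopropyl]-2-oxo-2H-pyran-6-carboxylate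
Conditions: 10 (1.5 equiv), [RhCl(C2H4)2]2 (2.5 mol %), (1R,4R)-2,5-diphenylbicyclo[2.2.2]octa-2,5-diene (5.5 mol %), KOH (10 mol %), 1,4-dioxane/H2O 10:1, 30 °C
Reagents that add atoms: none
Why: Hayashi–Miyaura 1,4-addition in which the aryl group passes from the chiral-diene rhodium complex to the Re face of the enal β-carbon, setting the diaryl methine that becomes C1, with diene ligands favouring 1,4- over 1,2-addition to enals and the excess boronic acid buffering the hydroxide.

**Step 6**
Reactants: 12 methyl 2-hydroxy-2-methoxyacetate; 13 nitromethane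
Product: 14 methyl 2-hydroxy-3-nitropropanoate (racemic)
Conditions: Et3N (10 mol %), THF, 0 °C to rt
Reagents that add atoms: none
Why: Henry (nitroaldol) addition of nitromethane to the methyl glyoxylate released from its hemiacetal; the carbinol centre is racemic and is removed in step 7.

**Step 7**
Reactants: 14 methyl 2-hydroxy-3-nitropropanoate
Product: 16 methyl (2E)-3-nitroprop-2-enoate, via mesylate 15 (not isolated)
Conditions: MsCl (1.1 equiv), Et3N (2.2 equiv), CH2Cl2, −20 to 0 °C
Reagents that add atoms: none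
Why: O-Mesylation followed by E1cB elimination through the nitronate should give the (E)-nitroacrylate, which is used at once.

**Step 8**
Reactants: 11 tert-butyl 4-[(1S)-1-[3,4-bis(benzyloxy)phenyl]-3-oxopropyl]-2-oxo-2H-pyran-6-carboxylate; 16 methyl (2E)-3-nitroprop-2-enoate
Product: 17 tert-butyl 4-[(1S,2S,3S)-1-[3,4-bis(benzyloxy)phenyl]-2-formyl-4-methoxy-3-(nitromethyl)-4-oxobutyl]-2-oxo-2H-pyran-6-carboxylate
Conditions: 16 (1.5 equiv), (R)-2-[diphenyl(trimethylsilyloxy)methyl]pyrrolidine (10 mol %), ClCH2CO2H (20 mol %), CH2Cl2, 0 °C to rt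
Reagents that add atoms: none
Why: Enamine-catalysed Michael addition of an aldehyde to a nitroalkene, in which the (R)-catalyst shields the Si face of the (E)-enamine so that the ester-bearing carbon of 16 bonds to the Re face of the α-carbon and sets the future C2 (S) under catalyst control, with the usual syn topicity at the ester-bearing carbon, a centre that is erased later.

**Step 9**
Reactants: 17 tert-butyl 4-[(1S,2S,3S)-1-[3,4-bis(benzyloxy)phenyl]-2-formyl-4-methoxy-3-(nitromethyl)-4-oxobutyl]-2-oxo-2H-pyran-6-carboxylate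
Product: 18 (2S,3S)-2-[(S)-[3,4-bis(benzyloxy)phenyl][6-(tert-butoxycarbonyl)-2-oxo-2H-pyran-4-yl]methyl]-4-methoxy-3-(nitromethyl)-4-oxobutanoic acid
Conditions: NaClO2, NaH2PO4, 2-methylbut-2-ene, t-BuOH/THF/H2O, 0 °C
Reagents that add atoms: sodium chlorite, [Na+].[O-]Cl=O
Why: Pinnick oxidation under buffered, mildly acidic conditions should convert the aldehyde into the C2 carboxylic acid without epimerising the α-centre or touching the nitro group, pyrone or benzyl ethers.

**Step 10**
Reactants: 18 (2S,3S)-2-[(S)-[3,4-bis(benzyloxy)phenyl][6-(tert-butoxycarbonyl)-2-oxo-2H-pyran-4-yl]methyl]-4-methoxy-3-(nitromethyl)-4-oxobutanoic acid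
Product: 21 methyl (4S)-4-[(S)-[3,4-bis(benzyloxy)phenyl][6-(tert-butoxycarbonyl)-2-oxo-2H-pyran-4-yl]methyl]-2-hydroxy-5-oxooxolane-3-carboxylate, via nitronate salt 19 (not isolated), via open oxo acid 20 (not isolated)
Conditions: DBU (2.2 equiv), THF, −20 °C, 15 min; then 15% aq. TiCl3 (5 equiv), NH4OAc buffer (pH 5–6), 0 °C to rt; 1 M HCl work-up
Reagents that add atoms: water, O
Why: Reductive Nef reaction, in which trivalent titanium (TiCl3) reduces the nitronate to the imine, water hydrolyses it to the C4 aldehyde, and the 1,4-related C2 carboxylic acid captures the aldehyde as the five-membered lactol (pseudo-acid) that stores C4 for the ring closure.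

**Step 11**
Reactants: 21 methyl (4S)-4-[(S)-[3,4-bis(benzyloxy)phenyl][6-(tert-butoxycarbonyl)-2-oxo-2H-pyran-4-yl]methyl]-2-hydroxy-5-oxooxolane-3-carboxylate
Product: 24 (1R,2S)-6,7-bis(benzyloxy)-1-(6-carboxy-2-oxo-2H-pyran-4-yl)-3-(methoxycarbonyl)-1,2-dihydronaphthalene-2-carboxylic acid, via bridged lactone 22 (not isolated), via tert-butyl ester 23 (not isolated)
Conditions: CF3CO2H/CH2Cl2 1:3, 0 °C to rt
Reagents that add atoms: none
Why: Protonation of the lactol hydroxyl and loss of water give a cyclic acyloxycarbenium ion at C4 (in equilibrium with the protonated open aldehyde), which is attacked by the aryl carbon para to the C7 benzyloxy group to form the C4–C4a bond and the transient benzo-fused 6-oxabicyclo[3.2.1]octan-7-one 22. The benzylic C4–O bond of 22, para to an ether oxygen, ionises in the same medium and the cation loses H-3, which opens the temporary lactone, places the double bond at C3=C4 and releases the C2 carboxylic acid, while the acid also cleaves the tert-butyl ester. The closest known reaction type is the acid-mediated Friedel–Crafts cyclodehydration of aryl-tethered aldehydes and 5-hydroxybutanolides to 1,2-dihydronaphthalenes. Ring B closes as a six-membered ring in the exo mode with respect to the C=O+ bond (the lactone oxygen stays outside the new ring), and the lactone ring, which is not in the target, is cleaved in the same operation. No lasting stereocenter is formed (C4 ends sp2), and C1 and C2 are carried through unchanged because no base is present and neither C–H bond takes part. The step needs regioselectivity on the arene (para rather than ortho to a benzyloxy group, secured by the stronger para activation and lower hindrance) and in the elimination (secured because C4 carries the leaving oxygen and only C3 carries a β-hydrogen).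

**Step 12**
Reactants: 24 (1R,2S)-6,7-bis(benzyloxy)-1-(6-carboxy-2-oxo-2H-pyran-4-yl)-3-(methoxycarbonyl)-1,2-dihydronaphthalene-2-carboxylic acid
Product: 25 (1R,2S)-1-(6-carboxy-2-oxo-2H-pyran-4-yl)-6,7-dihydroxy-3-(methoxycarbonyl)-1,2-dihydronaphthalene-2-carboxylic acid
Conditions: BCl3 (6 equiv), pentamethylbenzene (6 equiv), CH2Cl2, −78 °C; then MeOH/H2O
Reagents that add atoms: none
Why: Lewis-acid debenzylation of aryl benzyl ethers with pentamethylbenzene as a non-basic benzyl cation scavenger should free the catechol at −78 °C without hydrogenation of the C3=C4 bond or the pyrone, without cleaving the methyl ester and without epimerising C1 or C2.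

**Compound list**
1 | ethyl 3-methylbut-2-enoate | CCOC(=O)C=C(C)C | starting material
2 | diethyl oxalate | CCOC(=O)C(=O)OCC | starting material
3 | potassium 1,6-diethoxy-4-methyl-1,6-dioxohexa-2,4-dien-2-olate (mixture of double-bond isomers) | CCOC(=O)C([O-])=CC(C)=CC(=O)OCC.[K+] | intermediate
4 | ethyl 4-methyl-2-oxo-2H-pyran-6-carboxylate | CCOC(=O)C1=CC(C)=CC(=O)O1 | intermediate
5 | 4-methyl-2-oxo-2H-pyran-6-carboxylic acid | CC1=CC(=O)OC(C(=O)O)=C1 | intermediate
6 | tert-butyl 4-methyl-2-oxo-2H-pyran-6-carboxylate | CC1=CC(=O)OC(C(=O)OC(C)(C)C)=C1 | intermediate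
7 | tert-butyl 4-formyl-2-oxo-2H-pyran-6-carboxylate | O=CC1=CC(=O)OC(C(=O)OC(C)(C)C)=C1 | intermediate
8 | 2-(triphenylphosphoranylidene)acetaldehyde | O=CC=P(c1ccccc1)(c1ccccc1)c1ccccc1 | starting material
9 | tert-butyl 2-oxo-4-[(1E)-3-oxoprop-1-en-1-yl]-2H-pyran-6-carboxylate | O=C/C=C/C1=CC(=O)OC(C(=O)OC(C)(C)C)=C1 | intermediate
10 | [3,4-bis(benzyloxy)phenyl]boronic acid | OB(O)c1ccc(OCc2ccccc2)c(OCc2ccccc2)c1 | starting material
11 | tert-butyl 4-[(1S)-1-[3,4-bis(benzyloxy)phenyl]-3-oxopropyl]-2-oxo-2H-pyran-6-carboxylate | C(c1ccccc1)Oc1ccc(cc1OCc1ccccc1)[C@@H](c1cc(C(=O)OC(C)(C)C)oc(=O)c1)CC=O | intermediate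
12 | methyl 2-hydroxy-2-methoxyacetate | COC(O)C(=O)OC | starting material
13 | nitromethane | C[N+](=O)[O-] | starting material
14 | methyl 2-hydroxy-3-nitropropanoate (racemic) | COC(=O)C(O)C[N+](=O)[O-] | intermediate
15 | methyl 2-[(methylsulfonyl)oxy]-3-nitropropanoate (racemic) | COC(=O)C(OS(C)(=O)=O)C[N+](=O)[O-] | intermediate
16 | methyl (2E)-3-nitroprop-2-enoate | COC(=O)/C=C/[N+](=O)[O-] | intermediate
17 | tert-butyl 4-[(1S,2S,3S)-1-[3,4-bis(benzyloxy)phenyl]-2-formyl-4-methoxy-3-(nitromethyl)-4-oxobutyl]-2-oxo-2H-pyran-6-carboxylate | C(c1ccccc1)Oc1ccc(cc1OCc1ccccc1)[C@@H](c1cc(C(=O)OC(C)(C)C)oc(=O)c1)[C@@H]([C@H](C(=O)OC)C[N+](=O)[O-])C=O | intermediate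
18 | (2S,3S)-2-[(S)-[3,4-bis(benzyloxy)phenyl][6-(tert-butoxycarbonyl)-2-oxo-2H-pyran-4-yl]methyl]-4-methoxy-3-(nitromethyl)-4-oxobutanoic acid | C(c1ccccc1)Oc1ccc(cc1OCc1ccccc1)[C@@H](c1cc(C(=O)OC(C)(C)C)oc(=O)c1)[C@@H]([C@H](C(=O)OC)C[N+](=O)[O-])C(=O)O | intermediate
19 | bis(1,8-diazabicyclo[5.4.0]undec-7-enium) salt of the carboxylate nitronate of 18 | C(c1ccccc1)Oc1ccc(cc1OCc1ccccc1)[C@@H](c1cc(C(=O)OC(C)(C)C)oc(=O)c1)[C@@H]([C@H](C(=O)OC)C=[N+]([O-])[O-])C(=O)[O-].C1CCC2=[NH+]CCCN2CC1.C1CCC2=[NH+]CCCN2CC1 | intermediate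
20 | (2S)-2-[(S)-[3,4-bis(benzyloxy)phenyl][6-(tert-butoxycarbonyl)-2-oxo-2H-pyran-4-yl]methyl]-3-formyl-4-methoxy-4-oxobutanoic acid (both epimers at C3) | C(c1ccccc1)Oc1ccc(cc1OCc1ccccc1)[C@@H](c1cc(C(=O)OC(C)(C)C)oc(=O)c1)[C@@H](C(C=O)C(=O)OC)C(=O)O | intermediate
21 | methyl (4S)-4-[(S)-[3,4-bis(benzyloxy)phenyl][6-(tert-butoxycarbonyl)-2-oxo-2H-pyran-4-yl]methyl]-2-hydroxy-5-oxooxolane-3-carboxylate (mixture at oxolane C2 and C3) | C(c1ccccc1)Oc1ccc(cc1OCc1ccccc1)[C@@H](c1cc(C(=O)OC(C)(C)C)oc(=O)c1)[C@@H]1C(=O)OC(O)C1C(=O)OC | intermediate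
22 | (1R,2S,4S)-6,7-bis(benzyloxy)-1-[6-(tert-butoxycarbonyl)-2-oxo-2H-pyran-4-yl]-4-hydroxy-3-(methoxycarbonyl)-1,2,3,4-tetrahydronaphthalene-2-carboxylic acid 2,4-lactone (benzo-fused 6-oxabicyclo[3.2.1]octan-7-one; lactone bridge on the face opposite the pyrone; both epimers at C3) | COC(=O)C1[C@@H]2OC(=O)[C@H]1[C@H](c1cc(C(=O)OC(C)(C)C)oc(=O)c1)c1cc(OCc3ccccc3)c(OCc3ccccc3)cc12 | intermediate
23 | (1R,2S)-6,7-bis(benzyloxy)-1-[6-(tert-butoxycarbonyl)-2-oxo-2H-pyran-4-yl]-3-(methoxycarbonyl)-1,2-dihydronaphthalene-2-carboxylic acid | COC(=O)C1=Cc2cc(OCc3ccccc3)c(OCc3ccccc3)cc2[C@@H](c2cc(C(=O)OC(C)(C)C)oc(=O)c2)[C@@H]1C(=O)O | intermediate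
24 | (1R,2S)-6,7-bis(benzyloxy)-1-(6-carboxy-2-oxo-2H-pyran-4-yl)-3-(methoxycarbonyl)-1,2-dihydronaphthalene-2-carboxylic acid | COC(=O)C1=Cc2cc(OCc3ccccc3)c(OCc3ccccc3)cc2[C@@H](c2cc(C(=O)O)oc(=O)c2)[C@@H]1C(=O)O | intermediate
25 | (1R,2S)-1-(6-carboxy-2-oxo-2H-pyran-4-yl)-6,7-dihydroxy-3-(methoxycarbonyl)-1,2-dihydronaphthalene-2-carboxylic acid | COC(=O)C1=Cc2cc(O)c(O)cc2[C@@H](c2cc(C(=O)O)oc(=O)c2)[C@@H]1C(=O)O | target

**Step count**
Total: 12 steps. Longest linear sequence: 10 steps (steps 1–5 and 8–12); steps 6–7 are the side branch to 16.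

**Steps most likely to fail**

Step 10. The base needed to form the nitronate may instead trigger loss of nitrous acid from the β-nitro ester (giving the α-methylene ester) or open the pyrone, and the reduction may not stop cleanly at the aldehyde level. Fallback: starting from 18, the nitro group is reduced without a nitronate by SnCl2/PhSH/Et3N in MeCN at rt to the aldoxime (2S)-2-[(S)-[3,4-bis(benzyloxy)phenyl][6-(tert-butoxycarbonyl)-2-oxo-2H-pyran-4-yl]methyl]-3-[(hydroxyimino)methyl]-4-methoxy-4-oxobutanoic acid F1, which is isolated. Oxime exchange with aqueous glyoxylic acid in AcOH at rt should then release the aldehyde, which closes to lactol 21, where the route is rejoined.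

Step 8. The hindered β,β-diaryl aldehyde may form its enamine slowly, the secondary amine may be consumed by conjugate addition to the nitroacrylate or the pyrone, and the existing C1 centre may oppose the catalyst, giving poor facial selectivity at C2. Fallback (auxiliary control in place of catalyst control): from 11, Pinnick oxidation should give (3S)-3-[3,4-bis(benzyloxy)phenyl]-3-[6-(tert-butoxycarbonyl)-2-oxo-2H-pyran-4-yl]propanoic acid F2. Its pivaloyl mixed anhydride (t-BuCOCl, Et3N) acylates (R)-4-benzyl-1,3-oxazolidin-2-one in the presence of LiCl to the imide tert-butyl 4-[(1S)-1-[3,4-bis(benzyloxy)phenyl]-3-[(4R)-4-benzyl-2-oxo-1,3-oxazolidin-3-yl]-3-oxopropyl]-2-oxo-2H-pyran-6-carboxylate F3. Soft enolisation (TiCl4, i-Pr2NEt, CH2Cl2, −78 °C), which leaves the more acidic C1–H alone, and Michael addition of the chelated (Z)-chlorotitanium enolate to 16 on the face away from the benzyl group should give tert-butyl 4-[(1S,2S)-1-[3,4-bis(benzyloxy)phenyl]-2-[(4R)-4-benzyl-2-oxo-1,3-oxazolidine-3-carbonyl]-4-methoxy-3-(nitromethyl)-4-oxobutyl]-2-oxo-2H-pyran-6-carboxylate F4. LiOH/H2O2 (THF/H2O, 0 °C) removes the auxiliary and returns acid 18 (as a mixture at the ester-bearing carbon, which is erased in step 11).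

Step 3. Oxidation of the electron-poor 4-methylpyrone may be sluggish at temperatures where over-oxidation to the acid and acid-promoted loss of the tert-butyl ester compete. Fallback: from 6, condensation of the acidic 4-methyl group with Me2NCH(OMe)2 (DMF, 80 °C) should give the enamine tert-butyl 4-[(E)-2-(dimethylamino)ethenyl]-2-oxo-2H-pyran-6-carboxylate F5, whose C=C bond is cleaved by NaIO4 (THF/H2O, rt) to aldehyde 7, where the route is rejoined.

**Further compounds**
F1 | step 10 | (2S)-2-[(S)-[3,4-bis(benzyloxy)phenyl][6-(tert-butoxycarbonyl)-2-oxo-2H-pyran-4-yl]methyl]-3-[(hydroxyimino)methyl]-4-methoxy-4-oxobutanoic acid | C(c1ccccc1)Oc1ccc(cc1OCc1ccccc1)[C@@H](c1cc(C(=O)OC(C)(C)C)oc(=O)c1)[C@@H](C(C(=O)OC)C=NO)C(=O)O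
F2 | step 8 | (3S)-3-[3,4-bis(benzyloxy)phenyl]-3-[6-(tert-butoxycarbonyl)-2-oxo-2H-pyran-4-yl]propanoic acid | C(c1ccccc1)Oc1ccc(cc1OCc1ccccc1)[C@@H](c1cc(C(=O)OC(C)(C)C)oc(=O)c1)CC(=O)O
F3 | step 8 | tert-butyl 4-[(1S)-1-[3,4-bis(benzyloxy)phenyl]-3-[(4R)-4-benzyl-2-oxo-1,3-oxazolidin-3-yl]-3-oxopropyl]-2-oxo-2H-pyran-6-carboxylate | C(c1ccccc1)Oc1ccc(cc1OCc1ccccc1)[C@@H](c1cc(C(=O)OC(C)(C)C)oc(=O)c1)CC(=O)N1[C@H](Cc2ccccc2)COC1=O
F4 | step 8 | tert-butyl 4-[(1S,2S)-1-[3,4-bis(benzyloxy)phenyl]-2-[(4R)-4-benzyl-2-oxo-1,3-oxazolidine-3-carbonyl]-4-methoxy-3-(nitromethyl)-4-oxobutyl]-2-oxo-2H-pyran-6-carboxylate | C(c1ccccc1)Oc1ccc(cc1OCc1ccccc1)[C@@H](c1cc(C(=O)OC(C)(C)C)oc(=O)c1)[C@@H](C(C(=O)OC)C[N+](=O)[O-])C(=O)N1[C@H](Cc2ccccc2)COC1=O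
F5 | step 3 | tert-butyl 4-[(E)-2-(dimethylamino)ethenyl]-2-oxo-2H-pyran-6-carboxylate | CN(C)/C=C/C1=CC(=O)OC(C(=O)OC(C)(C)C)=C1
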